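**Overview**

1. Retrosynthesis: the hexasubstituted benzene ring is taken apart at C8a–C8, C7–C6 and C6–C5 (chroman numbering) into a 3-ethylidene-oxan-2-ylidene chromium complex, 2-butyne and one CO ligand. The complex is cut further at C4a=C5 (aldol with acetaldehyde), at O1–C8a (alkynol cycloisomerization on chromium) and at C4–C4a (acetylide alkylation), which leads back to geranylgeraniol.
2. Enabling feature: in the benzene ring C4a–C5–C6–C7–C8–C8a the ether oxygen O1 (on C8a) and the hydroxyl (on C6) are para, and O1 is already tied to C2 by the pyran ring. O1, the carbene carbon C8a and the alkene C4a=C5 can therefore sit in one cyclic alkoxycarbene, and C6 with its hydroxyl can come from CO.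
3. Forward order: the C16 side chain with its three alkenes is present from the first compound; the pyran ring closes as the oxan-2-ylidene complex (step 7); the benzene ring is built last (step 10) and appears directly as the free phenol.
4. Stereochemistry: C2 is the only stereocentre. It is set as a tertiary C–O bond by Sharpless epoxidation of geranylgeraniol with D-(−)-diethyl tartrate; that bond becomes O1–C2 and is never broken. The alkene geometry is bought with geranylgeraniol.

Key step: step 10

Remark: the CIP descriptor of the quaternary carbon reads S in complex 11 (and in 13 and F8) and R elsewhere, only because the ranking of its neighbours changes; no bond to this carbon is made or broken after step 1.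

**Route**

Step 1
Reactants: 1 (2E,6E,10E)-geranylgeraniol
Product: 2 (2R,3R)-2,3-epoxygeranylgeraniol
Conditions: Ti(OiPr)4 (10 mol %), D-(−)-diethyl tartrate (12 mol %), t-BuOOH, 4 Å molecular sieves, CH2Cl2, −20 °C
Reagents that add atoms: tert-butyl hydroperoxide, CC(C)(C)OO
Why: Sharpless asymmetric epoxidation: the titanium tartrate catalyst binds the allylic hydroxyl, so that of the four alkenes only C2=C3 is oxidised, and the D-(−)-tartrate directs oxygen to the face that gives the (2R,3R) epoxide, which sets the tertiary C–O stereocentre that becomes C2 of the chroman.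

Step 2
Reactants: 2 (2R,3R)-2,3-epoxygeranylgeraniol
Product: 3 (3R,6E,10E)-3,7,11,15-tetramethylhexadeca-6,10,14-triene-1,3-diol
Conditions: NaAlH2(OCH2CH2OCH3)2, THF, 0 °C to rt; aq. KNaC4H4O6 work-up
Reagents that add atoms: none
Why: Directed hydride opening of a 2,3-epoxy alcohol: the alkoxyaluminate formed on the primary oxygen delivers hydride within the molecule to C2, the less substituted epoxide carbon, so that the 1,3-diol forms with the tertiary C–O bond and its configuration untouched.

Step 3
Reactants: 3 (3R,6E,10E)-3,7,11,15-tetramethylhexadeca-6,10,14-triene-1,3-diol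
Product: 4 (3R,6E,10E)-3-hydroxy-3,7,11,15-tetramethylhexadeca-6,10,14-trien-1-yl 4-methylbenzenesulfonate
Conditions: TsCl (1.1 equiv), Et3N, DMAP (cat.), CH2Cl2, 0 °C
Reagents that add atoms: 4-methylbenzenesulfonyl chloride, Cc1ccc(cc1)S(Cl)(=O)=O
Why: Chemoselective sulfonylation of a primary alcohol next to a tertiary one, which is too hindered to react with TsCl at 0 °C.

Step 4
Reactants: 4 (3R,6E,10E)-3-hydroxy-3,7,11,15-tetramethylhexadeca-6,10,14-trien-1-yl 4-methylbenzenesulfonate
Product: 5 (3R,6E,10E)-3,7,11,15-tetramethyl-3-(triethylsilyloxy)hexadeca-6,10,14-trien-1-yl 4-methylbenzenesulfonate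
Conditions: Et3SiOSO2CF3, 2,6-lutidine, CH2Cl2, −78 to 0 °C
Reagents that add atoms: triethylsilyl trifluoromethanesulfonate, CC[Si](CC)(CC)OS(=O)(=O)C(F)(F)F
Why: Silylation of a hindered tertiary alcohol with a silyl triflate and a non-nucleophilic base, done to keep the alkoxide from closing an oxetane onto the tosylate in the basic step that follows.

Step 5
Reactants: 5 (3R,6E,10E)-3,7,11,15-tetramethyl-3-(triethylsilyloxy)hexadeca-6,10,14-trien-1-yl 4-methylbenzenesulfonate; 6 lithium acetylide ethylenediamine complex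
Product: 7 triethyl{[(5R,8E,12E)-5,9,13,17-tetramethyloctadeca-8,12,16-trien-1-yn-5-yl]oxy}silane
Conditions: LiC≡CH·H2NCH2CH2NH2 (3 equiv), DMSO, 15 °C to rt
Reagents that add atoms: none
Why: SN2 displacement of a primary tosylate by acetylide in DMSO, a standard chain extension to a terminal alkyne that leaves the silyl ether and the trisubstituted alkenes alone.

Step 6
Reactants: 7 triethyl{[(5R,8E,12E)-5,9,13,17-tetramethyloctadeca-8,12,16-trien-1-yn-5-yl]oxy}silane
Product: 8 (5R,8E,12E)-5,9,13,17-tetramethyloctadeca-8,12,16-trien-1-yn-5-ol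
Conditions: Bu4NF, THF, rt to 40 °C; H2O work-up
Reagents that add atoms: none
Why: Fluoride-induced desilylation, driven by the strength of the Si–F bond, releases the tertiary alcohol while the terminal alkyne and the alkenes are inert.

Step 7
Reactants: 8 (5R,8E,12E)-5,9,13,17-tetramethyloctadeca-8,12,16-trien-1-yn-5-ol; 9 chromium hexacarbonyl Cr(CO)6
Product: 11 pentacarbonyl{(6S)-6-methyl-6-[(3E,7E)-4,8,12-trimethyltrideca-3,7,11-trien-1-yl]oxan-2-ylidene}chromium, via Cr(CO)5(THF) 10 (not isolated)
Conditions: Cr(CO)6 (1.5 equiv), hν (Hg lamp, Pyrex), THF, 10 °C, Ar purge; then 8, THF, rt, dark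
Reagents that add atoms: none
Why: Cycloisomerization of a 4-alkyn-1-ol on zerovalent chromium: the terminal alkyne displaces THF from 10 and rearranges to the chromium vinylidene, whose metal-bound carbon is attacked by the tertiary hydroxyl in a six-membered ring closure (helped by the geminal substitution at the carbinol carbon), giving the cyclic alkoxycarbene complex with the stereocentre untouched, and the polyene is never irradiated because the photolysis is finished before 8 is added.

Step 8
Reactants: 11 pentacarbonyl{(6S)-6-methyl-6-[(3E,7E)-4,8,12-trimethyltrideca-3,7,11-trien-1-yl]oxan-2-ylidene}chromium; 12 acetaldehyde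
Product: 14 pentacarbonyl{(6R)-3-(1-hydroxyethyl)-6-methyl-6-[(3E,7E)-4,8,12-trimethyltrideca-3,7,11-trien-1-yl]oxan-2-ylidene}chromium (diastereomer mixture), via lithiated carbene complex 13 (not isolated)
Conditions: n-BuLi (1.05 equiv), THF, −78 °C; MeCHO (5 equiv), −78 °C; AcOH, THF, −78 °C
Reagents that add atoms: none
Why: Aldol addition of the alpha-anion of an alkoxycarbene complex to an unhindered aldehyde: the C3 hydrogens are the only acidic ones because the other neighbour of the ring oxygen is quaternary, cold addition of excess aldehyde with a cold acidic quench holds back the retro-aldol, and the two new stereocentres are of no consequence since both become sp2 carbons in step 9.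

Step 9
Reactants: 14 pentacarbonyl{(6R)-3-(1-hydroxyethyl)-6-methyl-6-[(3E,7E)-4,8,12-trimethyltrideca-3,7,11-trien-1-yl]oxan-2-ylidene}chromium
Product: 16 pentacarbonyl{(3E,6R)-3-ethylidene-6-methyl-6-[(3E,7E)-4,8,12-trimethyltrideca-3,7,11-trien-1-yl]oxan-2-ylidene}chromium, via secondary mesylate 15 (not isolated)
Conditions: CH3SO2Cl, Et3N, CH2Cl2, 0 °C
Reagents that add atoms: none
Why: Mesylation followed by E1cB elimination through the acidic alpha hydrogen gives the conjugated exocyclic alkene, and the E isomer should prevail because it keeps the methyl group away from the Cr(CO)5 fragment.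

Step 10
Reactants: 16 pentacarbonyl{(3E,6R)-3-ethylidene-6-methyl-6-[(3E,7E)-4,8,12-trimethyltrideca-3,7,11-trien-1-yl]oxan-2-ylidene}chromium; 17 2-butyne
Product: 19 (R)-alpha-tocotrienol, via tricarbonylchromium arene complex 18 (not isolated)
Conditions: 2-butyne (5 equiv), degassed THF, 55 °C, sealed tube; then CO (50 bar), 70 °C
Reagents that add atoms: none
Why: Dötz benzannulation of an alkenyl(alkoxy)carbene chromium complex with an alkyne: thermal loss of one CO lets 2-butyne coordinate and insert into the Cr=C bond (bond C8a–C8), a CO ligand then inserts (bond C7–C6) to give a chromium-bound dienylketene, the ketene carbon closes onto the ethylidene CH (bond C6–C5), and the C5 hydrogen shifts to oxygen to leave the phenol on Cr(CO)3, from which CO pressure frees 19 and returns Cr(CO)6. The closest known reaction type is the benzannulation of alpha-alkylidene 2-oxacycloalkylidene chromium complexes, described mainly for the five-membered oxacycle, so the six-membered case is an application within the same substrate class. The benzene ring closes by a six-electron electrocyclization of the triene C5=C4a–C8a=C8–C7=C6 (six-membered carbocycle), and the oxane ring, which holds O1 and C4 on the same side of the C8a–C4a bond, fixes the C8=C8a–C4a=C5 diene in the s-cis shape this needs. No stereocentre is formed and C2 is not involved, since the hindered aryl ether bond O1–C8a is present from step 7 and is not made by substitution. The step needs CO insertion and six-ring closure to win over five-ring closure without CO and over furan formation, which an alkenyl chromium carbene in an ethereal solvent with a dialkyl alkyne favours. The symmetry of 2-butyne removes any regiochemical question, and the isolated trisubstituted alkenes of the chain should not compete with the alkyne for the vacant site on chromium.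

**Compound list**

1 | (2E,6E,10E)-geranylgeraniol, (2E,6E,10E)-3,7,11,15-tetramethylhexadeca-2,6,10,14-tetraen-1-ol | CC(C)=CCC/C(C)=C/CC/C(C)=C/CC/C(C)=C/CO | starting material
2 | (2R,3R)-2,3-epoxygeranylgeraniol, {(2R,3R)-3-methyl-3-[(3E,7E)-4,8,12-trimethyltrideca-3,7,11-trien-1-yl]oxiran-2-yl}methanol | CC(C)=CCC/C(C)=C/CC/C(C)=C/CC[C@@]1(C)O[C@@H]1CO | intermediate
3 | (3R,6E,10E)-3,7,11,15-tetramethylhexadeca-6,10,14-triene-1,3-diol | CC(C)=CCC/C(C)=C/CC/C(C)=C/CC[C@@](C)(O)CCO | intermediate
4 | (3R,6E,10E)-3-hydroxy-3,7,11,15-tetramethylhexadeca-6,10,14-trien-1-yl 4-methylbenzenesulfonate | CC(C)=CCC/C(C)=C/CC/C(C)=C/CC[C@@](C)(O)CCOS(=O)(=O)c1ccc(C)cc1 | intermediate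
5 | (3R,6E,10E)-3,7,11,15-tetramethyl-3-(triethylsilyloxy)hexadeca-6,10,14-trien-1-yl 4-methylbenzenesulfonate | CC(C)=CCC/C(C)=C/CC/C(C)=C/CC[C@@](C)(O[Si](CC)(CC)CC)CCOS(=O)(=O)c1ccc(C)cc1 | intermediate
6 | lithium acetylide ethylenediamine complex, LiC≡CH·H2NCH2CH2NH2 | [Li]C#C.NCCN | starting material
7 | triethyl{[(5R,8E,12E)-5,9,13,17-tetramethyloctadeca-8,12,16-trien-1-yn-5-yl]oxy}silane | CC(C)=CCC/C(C)=C/CC/C(C)=C/CC[C@@](C)(O[Si](CC)(CC)CC)CCC#C | intermediate
8 | (5R,8E,12E)-5,9,13,17-tetramethyloctadeca-8,12,16-trien-1-yn-5-ol | CC(C)=CCC/C(C)=C/CC/C(C)=C/CC[C@@](C)(O)CCC#C | intermediate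
9 | chromium hexacarbonyl, Cr(CO)6 | O=C=[Cr](=C=O)(=C=O)(=C=O)(=C=O)=C=O | starting material
10 | pentacarbonyl(tetrahydrofuran)chromium, Cr(CO)5(THF) | C1CC[O+](C1)[Cr-](=C=O)(=C=O)(=C=O)(=C=O)=C=O | intermediate
11 | pentacarbonyl{(6S)-6-methyl-6-[(3E,7E)-4,8,12-trimethyltrideca-3,7,11-trien-1-yl]oxan-2-ylidene}chromium | CC(C)=CCC/C(C)=C/CC/C(C)=C/CC[C@]1(C)CCCC(=[Cr](=C=O)(=C=O)(=C=O)(=C=O)=C=O)O1 | intermediate
12 | acetaldehyde | CC=O | starting material
13 | lithium salt of complex 11 deprotonated at C3 of the oxane ring | CC(C)=CCC/C(C)=C/CC/C(C)=C/CC[C@]1(C)CC[CH-]C(=[Cr](=C=O)(=C=O)(=C=O)(=C=O)=C=O)O1.[Li+] | intermediate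
14 | pentacarbonyl{(6R)-3-(1-hydroxyethyl)-6-methyl-6-[(3E,7E)-4,8,12-trimethyltrideca-3,7,11-trien-1-yl]oxan-2-ylidene}chromium, diastereomer mixture at C3 and at the carbinol carbon | CC(C)=CCC/C(C)=C/CC/C(C)=C/CC[C@]1(C)CCC(C(C)O)C(=[Cr](=C=O)(=C=O)(=C=O)(=C=O)=C=O)O1 | intermediate
15 | methanesulfonate of 14, pentacarbonyl{(6R)-3-[1-(methylsulfonyloxy)ethyl]-6-methyl-6-[(3E,7E)-4,8,12-trimethyltrideca-3,7,11-trien-1-yl]oxan-2-ylidene}chromium | CC(C)=CCC/C(C)=C/CC/C(C)=C/CC[C@]1(C)CCC(C(C)OS(C)(=O)=O)C(=[Cr](=C=O)(=C=O)(=C=O)(=C=O)=C=O)O1 | intermediate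
16 | pentacarbonyl{(3E,6R)-3-ethylidene-6-methyl-6-[(3E,7E)-4,8,12-trimethyltrideca-3,7,11-trien-1-yl]oxan-2-ylidene}chromium | CC(C)=CCC/C(C)=C/CC/C(C)=C/CC[C@]1(C)CC/C(=C\C)C(=[Cr](=C=O)(=C=O)(=C=O)(=C=O)=C=O)O1 | intermediate
17 | 2-butyne | CC#CC | starting material
18 | tricarbonyl[η6-(R)-alpha-tocotrienol]chromium, Cr(CO)3 bound to the face of the benzene ring (metal fragment written as a separate component) | CC(C)=CCC/C(C)=C/CC/C(C)=C/CC[C@]1(C)CCc2c(C)c(O)c(C)c(C)c2O1.O=C=[Cr](=C=O)=C=O | intermediate
19 | (R)-alpha-tocotrienol, (2R)-2,5,7,8-tetramethyl-2-[(3E,7E)-4,8,12-trimethyltrideca-3,7,11-trien-1-yl]-3,4-dihydro-2H-chromen-6-ol | CC(C)=CCC/C(C)=C/CC/C(C)=C/CC[C@]1(C)CCc2c(C)c(O)c(C)c(C)c2O1 | target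

**Step count**

Total: 10 steps. Longest linear sequence: 10 steps, from 1.

**Steps most likely to fail**

Step 10. The annulation may close a five-membered ring without CO insertion, or the hindered tertiary-alkoxy carbene may lose its metal before the alkyne inserts. The fallback sets out from 5 and returns at 19; the arene is brought in preformed and the ring oxygen is joined to it afterwards. The Grignard reagent (2,5-dimethoxy-3,4,6-trimethylphenyl)magnesium bromide F1, made from the aryl bromide and Mg in THF, would be coupled with tosylate 5 under Li2CuCl4 catalysis (THF, −20 °C to rt). This should give triethyl{[(3R,6E,10E)-1-(2,5-dimethoxy-3,4,6-trimethylphenyl)-3,7,11,15-tetramethylhexadeca-6,10,14-trien-3-yl]oxy}silane F2. Bu4NF would free the tertiary alcohol (3R,6E,10E)-1-(2,5-dimethoxy-3,4,6-trimethylphenyl)-3,7,11,15-tetramethylhexadeca-6,10,14-trien-3-ol F3. (NH4)2Ce(NO3)6 in aqueous MeCN at 0 °C would oxidise the dimethoxyarene to the hydroxy quinone 2-[(3R,6E,10E)-3-hydroxy-3,7,11,15-tetramethylhexadeca-6,10,14-trien-1-yl]-3,5,6-trimethylcyclohexa-2,5-diene-1,4-dione F4. Na2S2O4 would reduce it to 2-[(3R,6E,10E)-3-hydroxy-3,7,11,15-tetramethylhexadeca-6,10,14-trien-1-yl]-3,5,6-trimethylbenzene-1,4-diol F5, and a catalytic amount of p-TsOH in degassed benzene would close this to 19. In the saturated (tocopherol) series this cyclodehydration is known to keep the configuration of the carbinol carbon, the side-chain oxygen adding to the ring carbon and becoming O1. The acid would have to be kept mild for the sake of the triene.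

Step 7. The tertiary hydroxyl may be too slow to capture the vinylidene in a six-membered closure, so that the alkyne oligomerises on chromium instead. The fallback sets out from 4 and returns at 11; the carbene carbon comes from a preformed alkoxycarbene complex. KOtBu in THF would close hydroxy tosylate 4 to (2R)-2-methyl-2-[(3E,7E)-4,8,12-trimethyltrideca-3,7,11-trien-1-yl]oxetane F6, without touching the C–O bond at the stereocentre. Pentacarbonyl[methoxy(methyl)carbene]chromium, (CO)5Cr=C(OCH3)CH3, would be deprotonated with n-BuLi at −78 °C to its lithium anion F7. With BF3·OEt2 this anion would open the oxetane at its CH2 terminus to pentacarbonyl[(5S,8E,12E)-5-hydroxy-1-methoxy-5,9,13,17-tetramethyloctadeca-8,12,16-trien-1-ylidene]chromium F8, formed as its alkoxide. On warming, the tertiary alkoxide would displace methoxide at the carbene carbon and give 11. This is the known annulation of carbene-complex anions with epoxides, extended by one ring atom.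

Step 8. The aldol addition may revert (retro-aldol), or proton transfer and self-condensation of the aldehyde may overtake it. The fallback sets out from 11 and returns at 16; the two carbons are attached by an irreversible alkylation. The lithium anion 13 would be alkylated at −78 °C with 1-chloroethyl methyl ether (CC(Cl)OC) to give pentacarbonyl{(6R)-3-(1-methoxyethyl)-6-methyl-6-[(3E,7E)-4,8,12-trimethyltrideca-3,7,11-trien-1-yl]oxan-2-ylidene}chromium F9. Elimination of methanol on basic Al2O3 would then give 16, in analogy to the known route to alpha-methylene oxacarbene complexes from chloromethyl methyl ether.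

**Further compounds**

F1 | step 10 | (2,5-dimethoxy-3,4,6-trimethylphenyl)magnesium bromide | COc1c(C)c(C)c(OC)c(C)c1[Mg]Br
F2 | step 10 | triethyl{[(3R,6E,10E)-1-(2,5-dimethoxy-3,4,6-trimethylphenyl)-3,7,11,15-tetramethylhexadeca-6,10,14-trien-3-yl]oxy}silane | CC(C)=CCC/C(C)=C/CC/C(C)=C/CC[C@@](C)(O[Si](CC)(CC)CC)CCc1c(C)c(OC)c(C)c(C)c1OC
F3 | step 10 | (3R,6E,10E)-1-(2,5-dimethoxy-3,4,6-trimethylphenyl)-3,7,11,15-tetramethylhexadeca-6,10,14-trien-3-ol | CC(C)=CCC/C(C)=C/CC/C(C)=C/CC[C@@](C)(O)CCc1c(C)c(OC)c(C)c(C)c1OC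
F4 | step 10 | 2-[(3R,6E,10E)-3-hydroxy-3,7,11,15-tetramethylhexadeca-6,10,14-trien-1-yl]-3,5,6-trimethylcyclohexa-2,5-diene-1,4-dione | CC(C)=CCC/C(C)=C/CC/C(C)=C/CC[C@@](C)(O)CCC1=C(C)C(=O)C(C)=C(C)C1=O
F5 | step 10 | 2-[(3R,6E,10E)-3-hydroxy-3,7,11,15-tetramethylhexadeca-6,10,14-trien-1-yl]-3,5,6-trimethylbenzene-1,4-diol | CC(C)=CCC/C(C)=C/CC/C(C)=C/CC[C@@](C)(O)CCc1c(C)c(O)c(C)c(C)c1O
F6 | step 7 | (2R)-2-methyl-2-[(3E,7E)-4,8,12-trimethyltrideca-3,7,11-trien-1-yl]oxetane | CC(C)=CCC/C(C)=C/CC/C(C)=C/CC[C@]1(C)CCO1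
F7 | step 7 | lithium anion of pentacarbonyl[methoxy(methyl)carbene]chromium | [Li+].[CH2-]C(OC)=[Cr](=C=O)(=C=O)(=C=O)(=C=O)=C=O
F8 | step 7 | pentacarbonyl[(5S,8E,12E)-5-hydroxy-1-methoxy-5,9,13,17-tetramethyloctadeca-8,12,16-trien-1-ylidene]chromium | CC(C)=CCC/C(C)=C/CC/C(C)=C/CC[C@@](C)(O)CCCC(OC)=[Cr](=C=O)(=C=O)(=C=O)(=C=O)=C=O
F9 | step 8 | pentacarbonyl{(6R)-3-(1-methoxyethyl)-6-methyl-6-[(3E,7E)-4,8,12-trimethyltrideca-3,7,11-trien-1-yl]oxan-2-ylidene}chromium | CC(C)=CCC/C(C)=C/CC/C(C)=C/CC[C@]1(C)CCC(C(C)OC)C(=[Cr](=C=O)(=C=O)(=C=O)(=C=O)=C=O)O1
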